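Reagent left over by the substrate can still reach the partner, and the target needs both open intermediate and second intermediate at once.

    substrate + reagent → open intermediate (k1 = 1460 /M/s)
    reagent + partner → second intermediate (k2 = 102 /M/s)
    open intermediate + second intermediate → target (k3 = 355 /M/s)
    2 second intermediate → homo product (k4 = 98.3 /M/s)
    open intermediate + capture agent → trapped intermediate (k5 = 885 /M/s)

| setting | north | south | north-west | east | north-east |
|---|---|---|---|---|---|
| substrate | 0.10 mM | 0.20 mM | 0.40 mM | 0.80 mM | 1.5 mM |
| partner | 0.240 mM | 0.240 mM | 0.240 mM | 0.240 mM | 0.240 mM |
| reagent | 0.500 mM | 0.500 mM | 0.500 mM | 0.500 mM | 0.500 mM |
| capture agent | 0.200 mM | 0.200 mM | 0.200 mM | 0.200 mM | 0.200 mM |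
| time | 6.0 s | 6.0 s | 6.0 s | 6.0 s | 6.0 s |

- a step written with two of one species runs at k times the square of its concentration and takes two of it each time
- "hardly changes" means that all values lie within two and a half points (for a concentration: within two and a half percent of the largest)
- run time (north): 6.0 s

- [target] at the end for north, south, north-west, east, north-east, in this order
- how that number moves from the first to the last of them (hardly changes / falls all the way / falls, then rises / rises, then falls / rises all the way)

We follow the reagent, which substrate and partner both consume. We call the split the rate of its use by substrate over its use by partner at the start, k1[substrate]/k2[partner]. If the split held, substrate would receive the fraction split/(one plus split) of the reagent. Substrate and reagent then run out together when this share equals the substrate charge. That charge is the reagent charge less a toll of 0.0168 mM paid to the partner, which comes to 0.483 mM; we call it the crossing charge. The spare reagent is the crossing charge less the substrate charge.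

| Flask | Substrate charged | Spare reagent | Split |
|---|---|---|---|
| north | 0.10 mM | 0.383 mM | 5.96 |
| south | 0.20 mM | 0.283 mM | 11.9 |
| north-west | 0.40 mM | 0.0830 mM | 23.9 |
| east | 0.80 mM | −0.317 mM | 47.7 |
| north-east | 1.5 mM | −1.02 mM | 89.5 |

Reading down the split column, at the start substrate takes reagent faster than partner even in north. Reading down the spare column, north, south and north-west keep a positive spare, and each is charged with more substrate than the one before . In east the spare turns negative: reagent becomes the limiting reagent, and the partner's share shrinks as the split climbs. Target formation runs on the product of the two intermediates, so we score each shape by where the crossing charge stands among the substrate charges; because it stands inside their range, the shape we expect is rises, then falls, turning near the crossing charge. Our reckoning goes no further and gives no target values.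

The forecast gives 0.0034 mM, 0.0057 mM, 0.0083 mM, 0.0062 mM and 0.004 mM, with the shape rises, then falls, and says “Target peaks near 0.4 mM substrate”. We agree on the shape but place the turn higher.

The simulation gives 0.00310 mM, 0.00528 mM, 0.00708 mM, 0.00571 mM and 0.00322 mM, with the shape rises, then falls. The row, as read, turns at 0.44 mM, lower than the crossing charge. In north, below the crossing charge, substrate used reagent 6.0 times as fast as partner at the start and 0.23 times as fast at 6.00 s, with 70 % of the reagent charge still there. For north-east, the charge less the crossing charge leaves 1.02 mM of substrate over, and at 6.00 s, with reagent down to 0.0087 % of its charge, substrate stands at 1.01 mM.

All constants are invented; what happens was integrated by code.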